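Early on, the theta run already reads E at 2.7% at 6.00 min, about the same as its 2.7% at 80.0 min.

| setting | theta | epsilon | flask |
|---|---|---|---|
| E | 0.50 mM | 2 mM | 1.0 mM |
| remark | run made earlier | run made earlier |  |
| time |  |  | 1.0 h |

- theta (time / min: E / %, J / %, D / %): 6.00: 2.7, 72.9, 14.2; 20.0: 2.7, 77.1, 13.2; 30.0: 5.2, 76.4, 14.9; 50.0: 2.7, 77.0, 15.0; 80.0: 2.7, 76.5, 12.6
- epsilon (time / min: E / %, J / %, D / %): 15.0: 0, 94.6, 2.8; 30.0: 0, 94.3, 3.8; 40.0: 0.2, 95.5, 1.1; 60.0: 0, 93.4, 4.5; 80.0: 3.1, 93.2, 3.9

(scatter of a reading: 1 percentage point)

- what is said of J includes X
- X is a solid; its amount is given per volume of the solution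
- the numbers in the tables scatter by 1 percentage point (one standard deviation)
- on the list of suspects stand: X <-> J; Z <-> D; E <-> J; E <-> G; J <-> Z
- what has gone from E into another species counts as reacted, even if it can come back
- the reaction counts as stopped when no species that holds the E changes by six tenths of a point or more over the second half of the time

1. why nothing more happens at 1.0 h, or that something still does (it is still moving / forward and back rates have come level)
2. part of the E gone at 1.0 h
3. the J standing at 1.0 h, as a percentage of the E charged
4. the D standing at 1.0 h, as a percentage of the E charged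
5. the Z standing at 1.0 h, as a percentage of the E charged
6. amount of J if the flask were left three thousand times as long, in percent of the E charged

The percentages of J differ widely between the two runs, but a balance on the E charged, taken in millimolar, brings them together. Call the holding the amount of the charge that stands outside J and its crystals, that is, the charge times the part not read as J. The theta readings from 20.0 min on give 0.116 mM, and the epsilon readings give 0.116 mM, about the same. Charges a factor of 4.00 apart thus leave about one holding as read, and the excess appears as J. My own reckoning for the flask subtracts this holding from 1.0 mM and gives J at 88.4%.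

The forecast reaches the same J: 88.4%, with 98.6% of E gone, D at 7%, Z at 2%, 88.4% of J at long times, and the ending "forward and back rates have come level". Its grounds are that “every solution species sits at a fixed concentration”.

The flask gives 88.2% of J, 98.3% of E gone, D at 6.74%, Z at 2.81%, 88.2% of J at long times, and the ending "forward and back rates have come level".

    X ⇌ J, rate k1*(cs1 - [J]) while solid is left; crystals form when [J] > cs1 (solubility = 0.0120 mM, k = 0.180 s⁻¹)
    Z ⇌ D (K = 2.40, k = 0.0423 s⁻¹)
    E ⇌ J (K = 0.725, k = 0.0175 s⁻¹)
    E ⇌ G (K = 0.353, k = 0.0157 s⁻¹)
    J ⇌ Z (K = 2.34, k = 0.0668 s⁻¹)

In this flask D stands at 6.74% at 1.00 h because D returns to Z, and in the run without that return D stands at >99.9%. The flask at 1.00 h has 87.0% of its charge as X, and its outside amount comes to 0.118 mM. Conversion has moved by 5 points at 0.249 mM of E, against 1.0 mM in this flask. In a neighbour flask with 1.7 mM of E, the holding of 0.116 mM puts J at 93.2%, and that flask stands at 93.1%.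

All runs stem from a simulated flask with made-up constants; the scatter is artificial.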